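Ring C is read as the [4+2] adduct of an O-aryl oxocarbenium ion (cationic 2-oxadiene C2=O1–C8a=C4a) and a ketene equivalent (C3–C4). An enantioselective oxa-Povarov annulation of ethoxyacetylene with the cation released from an acyclic aryloxy(4-methoxyphenyl)methyl pivalate forms C2–C3 and C4–C4a in one operation and sets C2; hydrolysis of the enol ether unveils the C4 ketone. The step exploits the local symmetry of ring A: O1 lies para to the C6 prenyl group, so the two ortho carbons (future C4a and C8) of the phenol precursor are equivalent and only the 6-prenyl flavanone can form.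

Key step: step 5

Remark: the acetal carbon of 9 and 10 is a stereocentre that becomes planar on ionisation in step 5, so both are made and used as racemates. The target is (2S), the configuration of the natural flavanones.

Step 1
Reactants: 1 5-chlorobenzene-1,3-diol (5-chlororesorcinol)
Product: 2 1-chloro-3,5-bis(methoxymethoxy)benzene
Conditions: MOMCl (2.5 equiv), iPr2NEt (3 equiv), CH2Cl2, 0 °C → rt
Reagents that add atoms: chloromethyl methyl ether (MOMCl), COCCl
Why: Williamson-type O-alkylation of both phenols by the reactive α-chloro ether should give the bis-MOM ether, whose acetal oxygens are the directing groups for step 2 and are removable later without touching the aryl methyl ether of the target.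

Step 2
Reactants: 2 1-chloro-3,5-bis(methoxymethoxy)benzene; 3 1-bromo-3-methylbut-2-ene (prenyl bromide)
Product: 5 5-chloro-1,3-bis(methoxymethoxy)-2-(3-methylbut-2-en-1-yl)benzene, via aryllithium 4 (not isolated)
Conditions: n-BuLi (1.1 equiv), THF, −20 °C; then CuI (10 mol %), 3 (1.3 equiv), −40 °C → rt
Reagents that add atoms: none
Why: Directed ortho-metalation should take place at the carbon flanked by both MOM ethers (two coordinating groups, against one for the carbons beside chlorine, and an aryl chloride does not undergo lithium–halogen exchange with n-BuLi), and copper-assisted SN2 allylation of the aryllithium installs the prenyl group.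

Step 3
Reactants: 5 5-chloro-1,3-bis(methoxymethoxy)-2-(3-methylbut-2-en-1-yl)benzene
Product: 6 3,5-bis(methoxymethoxy)-4-(3-methylbut-2-en-1-yl)phenol
Conditions: Pd2(dba)3 (2 mol %), tBuXPhos (8 mol %), KOH (3 equiv), 1,4-dioxane/H2O 1:1, 100 °C; then aq. NH4Cl
Reagents that add atoms: potassium hydroxide, [K+].[OH-]
Why: Buchwald-type hydroxylation of the aryl chloride (oxidative addition to zerovalent palladium, hydroxide exchange and C–O reductive elimination from divalent palladium, enabled by the bulky biarylphosphine) should free the one phenol that lies para to the prenyl group, the MOM ethers and the trisubstituted alkene being stable to aqueous base.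

Step 4
Reactants: 6 3,5-bis(methoxymethoxy)-4-(3-methylbut-2-en-1-yl)phenol; 7 4-methoxybenzaldehyde; 8 2,2-dimethylpropanoyl chloride (pivaloyl chloride)
Product: 10 [3,5-bis(methoxymethoxy)-4-(3-methylbut-2-en-1-yl)phenoxy](4-methoxyphenyl)methyl 2,2-dimethylpropanoate (racemic), via chloro ester 9 (not isolated)
Conditions: (a) 7, 8, ZnCl2 (2 mol %), CH2Cl2, 0 °C → rt; (b) 6, NaH, THF/DMF, 0 °C, then the solution of 9, −20 → 0 °C; aq. NaHCO3 work-up, Et3N-deactivated silica
Reagents that add atoms: none
Why: ZnCl2-catalysed addition of the acyl chloride across the aldehyde gives the α-chloroalkyl ester 9, whose labile benzylic chloride should be displaced at oxygen by the phenoxide of 6 (Williamson-type etherification as used for acyloxyalkyl ethers of phenols), the bulky pivaloyl group disfavouring acyl transfer; the acetal stereocentre forms racemic and is erased in step 5.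

Step 5
Reactants: 10 [3,5-bis(methoxymethoxy)-4-(3-methylbut-2-en-1-yl)phenoxy](4-methoxyphenyl)methyl 2,2-dimethylpropanoate; 11 ethoxyethyne (ethoxyacetylene)
Product: 14 (2S)-5,7-bis(methoxymethoxy)-2-(4-methoxyphenyl)-6-(3-methylbut-2-en-1-yl)-2,3-dihydro-4H-chromen-4-one, via oxocarbenium triflate 12 (not isolated), via enol ether 13 (not isolated)
Conditions: 11 (3 equiv), chiral arylpyrrolidine-derived squaramide hydrogen-bond donor (12 mol %), Me3SiOTf (10 mol %), t-BuOMe, −78 °C, slow addition of 10; then 1 M aq. HCl, THF, 0 °C
Reagents that add atoms: water, O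
Why: Proposed new method: the squaramide-bound Me3SiOTf ionises the pivalate of 10 to the O-aryl oxocarbenium triflate 12, the terminal carbon of ethoxyacetylene adds to its carbenium carbon (C2–C3), the α-ethoxyvinyl (ketenium) cation so formed is captured at once by the ortho carbon of ring A (C4–C4a), the proton and the silyl pivalate are absorbed by a second equivalent of the ynol ether so that Me3SiOTf is returned, and the acidic work-up hydrolyses enol ether 13 to ketone 14. The closest known reaction types are the Lewis-acid-mediated oxa-Povarov annulation of aryl oxocarbenium ions with alkenes (a stepwise polar [4+2] cycloaddition of the cationic 2-oxadiene C2=O1–C8a=C4a), the asymmetric Povarov reaction of N-aryl iminium ions under chiral hydrogen-bond-donor ion-pair catalysis, and squaramide/silyl triflate-catalysed enantioselective additions to aryl-substituted oxocarbenium ions; an ynol ether as the 2π partner and enantiocontrol over an O-aryl oxocarbenium ion are the unproven elements. Ring C closes by a 6-exo-dig Friedel–Crafts attack of C4a on the ketenium carbon (the C=O π bond that is consumed lies outside the new ring, the C3=C4 bond inside it). The only new stereocentre, C2, is set in the first C–C bond formation by the chiral squaramide·triflate anion, which should shield one face of the planar cation 12; the sense of induction cannot be predicted with confidence, so the catalyst antipode that delivers 2S is fixed in a first screen, and 14 is recrystallised if enrichment is needed. The step needs regio- and chemoselectivity: the two ortho carbons of ring A are equivalent because O1 is para to the prenyl group, so only the 6-prenyl skeleton can form; closure onto the anisyl ring would require a five-membered ring at a carbon meta to its methoxy group; pivalate is a far better leaving group than the aryloxide, so only the O-aryl cation is generated; and the excess ynol ether should outcompete the prenyl alkene and the enol ether 13 for 12.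

Step 6
Reactants: 14 (2S)-5,7-bis(methoxymethoxy)-2-(4-methoxyphenyl)-6-(3-methylbut-2-en-1-yl)-2,3-dihydro-4H-chromen-4-one
Product: 15 (2S)-5,7-dihydroxy-2-(4-methoxyphenyl)-6-(3-methylbut-2-en-1-yl)-2,3-dihydro-4H-chromen-4-one
Conditions: 3 M aq. HCl/MeOH 1:5, 40 °C, stopped at full conversion
Reagents that add atoms: none
Why: Acid-catalysed methanolysis of the two MOM acetals (the 5-O-MOM assisted by the peri carbonyl) should free both phenols without base, under which flavanones racemise by retro-oxa-Michael ring opening, and under conditions too mild for addition of the flanking phenols to the prenyl alkene, so C2 stays untouched.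

Compound list
1 | 5-chlorobenzene-1,3-diol | Oc1cc(O)cc(Cl)c1 | starting material
2 | 1-chloro-3,5-bis(methoxymethoxy)benzene | COCOc1cc(Cl)cc(OCOC)c1 | intermediate
3 | 1-bromo-3-methylbut-2-ene | CC(C)=CCBr | starting material
4 | [4-chloro-2,6-bis(methoxymethoxy)phenyl]lithium | [Li]c1c(OCOC)cc(Cl)cc1OCOC | intermediate
5 | 5-chloro-1,3-bis(methoxymethoxy)-2-(3-methylbut-2-en-1-yl)benzene | COCOc1cc(Cl)cc(OCOC)c1CC=C(C)C | intermediate
6 | 3,5-bis(methoxymethoxy)-4-(3-methylbut-2-en-1-yl)phenol | COCOc1cc(O)cc(OCOC)c1CC=C(C)C | intermediate
7 | 4-methoxybenzaldehyde | COc1ccc(C=O)cc1 | starting material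
8 | 2,2-dimethylpropanoyl chloride | CC(C)(C)C(Cl)=O | starting material
9 | chloro(4-methoxyphenyl)methyl 2,2-dimethylpropanoate (racemic) | COc1ccc(C(Cl)OC(=O)C(C)(C)C)cc1 | intermediate
10 | [3,5-bis(methoxymethoxy)-4-(3-methylbut-2-en-1-yl)phenoxy](4-methoxyphenyl)methyl 2,2-dimethylpropanoate (racemic) | COc1ccc(C(Oc2cc(OCOC)c(CC=C(C)C)c(OCOC)c2)OC(=O)C(C)(C)C)cc1 | intermediate
11 | ethoxyethyne | CCOC#C | starting material
12 | [3,5-bis(methoxymethoxy)-4-(3-methylbut-2-en-1-yl)phenyl](4-methoxybenzylidene)oxonium trifluoromethanesulfonate, held as the ion pair with the squaramide | COc1ccc(C=[O+]c2cc(OCOC)c(CC=C(C)C)c(OCOC)c2)cc1.[O-]S(=O)(=O)C(F)(F)F | intermediate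
13 | (2S)-4-ethoxy-5,7-bis(methoxymethoxy)-2-(4-methoxyphenyl)-6-(3-methylbut-2-en-1-yl)-2H-chromene | COc1ccc([C@@H]2C=C(OCC)c3c(cc(OCOC)c(CC=C(C)C)c3OCOC)O2)cc1 | intermediate
14 | (2S)-5,7-bis(methoxymethoxy)-2-(4-methoxyphenyl)-6-(3-methylbut-2-en-1-yl)-2,3-dihydro-4H-chromen-4-one | COc1ccc([C@@H]2CC(=O)c3c(cc(OCOC)c(CC=C(C)C)c3OCOC)O2)cc1 | intermediate
15 | (2S)-5,7-dihydroxy-2-(4-methoxyphenyl)-6-(3-methylbut-2-en-1-yl)-2,3-dihydro-4H-chromen-4-one | COc1ccc([C@@H]2CC(=O)c3c(cc(O)c(CC=C(C)C)c3O)O2)cc1 | target

Total step count: 6. Longest linear sequence: 6 steps (1 → 15, steps 1 to 6; 3, 7, 8 and 11 enter as purchased reagents).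

Steps most likely to fail

First, step 5. Facial discrimination of the acyclic oxocarbenium ion pair may be poor. The ketenium ion may be diverted by attack of the aryl ether oxygen (four-membered oxonium, ring opening to an aryl cinnamate). The ynol ether may polymerise under acid. The enol ether may ionise at C2–O1 and racemise, or hold the proton and stall turnover. The fallback uses known reactions only, sets out from 6 and rejoins the route at 14. Commercial ethyl 3-(4-methoxyphenyl)-3-oxopropanoate (CCOC(=O)CC(=O)c1ccc(OC)cc1) is reduced by Noyori hydrogenation (H2, RuCl2[(S)-BINAP], EtOH; the ligand antipode is confirmed on the product) to ethyl (3R)-3-hydroxy-3-(4-methoxyphenyl)propanoate F1. Mitsunobu etherification of 6 with F1 (PPh3, DIAD, toluene, −20 °C) should give, with inversion, ethyl (3S)-3-[3,5-bis(methoxymethoxy)-4-(3-methylbut-2-en-1-yl)phenoxy]-3-(4-methoxyphenyl)propanoate F2. LiOH in THF/H2O at 0 °C gives (3S)-3-[3,5-bis(methoxymethoxy)-4-(3-methylbut-2-en-1-yl)phenoxy]-3-(4-methoxyphenyl)propanoic acid F3. Intramolecular Friedel–Crafts acylation of F3 through the mixed anhydride ((CF3CO)2O, CH2Cl2, 0 °C) at either of the two equivalent ortho carbons closes ring C to 14. This path gives up the one-operation annulation but keeps the symmetry argument for the 6-prenyl isomer.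

Second, step 4. The adduct of the electron-rich aldehyde and the acyl chloride may form incompletely, the ambident phenoxide may be alkylated at carbon or acylated, and the mixed acetal may hydrolyse on isolation. The fallback changes the leaving group and the way the acetal carbon is built; it sets out from 6 and 7 and rejoins the route at 14. Aldehyde 7 is condensed with 1H-benzotriazole and the adduct is treated with SOCl2 to give 1-[chloro(4-methoxyphenyl)methyl]-1H-benzotriazole F4. The sodium salt of 6 (NaH, THF) displaces the chloride to give the stable, chromatographable 1-{[3,5-bis(methoxymethoxy)-4-(3-methylbut-2-en-1-yl)phenoxy](4-methoxyphenyl)methyl}-1H-benzotriazole F5. F5 then takes the place of 10 under the conditions of step 5, with benzotriazolide as the group that ionises, and gives 14.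

Third, step 2. Metalation may occur in part beside the chlorine, where loss of LiCl to an aryne follows on warming, and allylation may give some SN2′ product. The fallback changes the order of events; it sets out from 2 and rejoins the route at 6. The chlorine is replaced first under the conditions of step 3 to give 3,5-bis(methoxymethoxy)phenol F6. Silylation (iPr3SiCl, imidazole, DMF) gives [3,5-bis(methoxymethoxy)phenoxy]tri(propan-2-yl)silane F7. Metalation (n-BuLi, THF, 0 °C), now on a ring without halogen and with the bulky silyl ether shielding its own ortho carbons, followed by CuI (10 mol %) and 3, gives [3,5-bis(methoxymethoxy)-4-(3-methylbut-2-en-1-yl)phenoxy]tri(propan-2-yl)silane F8. Bu4NF in THF at 0 °C then returns phenol 6.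

Further compounds
F1 | step 5 | ethyl (3R)-3-hydroxy-3-(4-methoxyphenyl)propanoate | CCOC(=O)C[C@@H](O)c1ccc(OC)cc1
F2 | step 5 | ethyl (3S)-3-[3,5-bis(methoxymethoxy)-4-(3-methylbut-2-en-1-yl)phenoxy]-3-(4-methoxyphenyl)propanoate | CCOC(=O)C[C@H](Oc1cc(OCOC)c(CC=C(C)C)c(OCOC)c1)c1ccc(OC)cc1
F3 | step 5 | (3S)-3-[3,5-bis(methoxymethoxy)-4-(3-methylbut-2-en-1-yl)phenoxy]-3-(4-methoxyphenyl)propanoic acid | OC(=O)C[C@H](Oc1cc(OCOC)c(CC=C(C)C)c(OCOC)c1)c1ccc(OC)cc1
F4 | step 4 | 1-[chloro(4-methoxyphenyl)methyl]-1H-benzotriazole (racemic) | COc1ccc(C(Cl)n2nnc3ccccc32)cc1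
F5 | step 4 | 1-{[3,5-bis(methoxymethoxy)-4-(3-methylbut-2-en-1-yl)phenoxy](4-methoxyphenyl)methyl}-1H-benzotriazole (racemic) | COc1ccc(C(Oc2cc(OCOC)c(CC=C(C)C)c(OCOC)c2)n2nnc3ccccc32)cc1
F6 | step 2 | 3,5-bis(methoxymethoxy)phenol | COCOc1cc(O)cc(OCOC)c1
F7 | step 2 | [3,5-bis(methoxymethoxy)phenoxy]tri(propan-2-yl)silane | COCOc1cc(O[Si](C(C)C)(C(C)C)C(C)C)cc(OCOC)c1
F8 | step 2 | [3,5-bis(methoxymethoxy)-4-(3-methylbut-2-en-1-yl)phenoxy]tri(propan-2-yl)silane | COCOc1cc(O[Si](C(C)C)(C(C)C)C(C)C)cc(OCOC)c1CC=C(C)C
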